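## Retrosynthetic overview

1. Target (meso) ⇐ bis(methyl ketone) bis(silyl ether), by twofold α-alkenylation of the two acetyl groups with 1-bromo-2-methylprop-1-ene, then desilylation.
2. The Z,Z-diene ⇐ two successive Z-selective Wittig reactions of the two antipodal α-silyloxy ketones with the four-carbon bis(phosphonium) salt; one antipode first, the other second, so the dimer is meso by construction.
3. Each α-silyloxy ketone ⇐ epoxy ketone by a stereospecific semipinacol 1,2-methyl shift (new step): the oxirane oxygen stays on C2 and the methyl enters anti, so acetyl and oxygen end up cis.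
4. Key C–O bonds: enantioselective epoxidation of 3-(2-hydroxypropan-2-yl)cyclohex-2-en-1-one, run once with each pseudo-enantiomeric amine catalyst; the enone comes from 1-acetylcyclohexene (CH3Li, then allylic oxidation).
5. Ring order: no carbocycle is built; both cyclohexanes come from the starting material, and the only ring made (then opened) is the oxirane.

Assumption: the given SMILES is a meso compound (ring A 1R,2S; ring B 1S,2R; both exocyclic alkenes Z), so exactly this stereoisomer is made by joining the two enantiomeric halves; which cinchona-derived catalyst gives which epoxide antipode is assigned by analogy and does not matter, because both antipodes are carried forward in equal amounts.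

## Route

Step 1
Reactants: 1 1-(cyclohex-1-en-1-yl)ethan-1-one
Product: 2 2-(cyclohex-1-en-1-yl)propan-2-ol
Conditions: CH3Li (1.2 equiv), Et2O, −78 → 0 °C; H2O
Reagents that add atoms: methyllithium, C[Li]
Why: 1,2-addition of CH3Li to the enone carbonyl gives the tertiary allylic alcohol; no stereocentre is formed.

Step 2
Reactants: 2 2-(cyclohex-1-en-1-yl)propan-2-ol
Product: 3 3-(2-hydroxypropan-2-yl)cyclohex-2-en-1-one
Conditions: Rh2(cap)4 (cap = caprolactamate, 1 mol%), t-BuOOH (70% aq., 5 equiv), K2CO3, CH2Cl2, rt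
Reagents that add atoms: tert-butyl hydroperoxide, CC(C)(C)OO
Why: radical allylic C–H oxidation with t-BuOOH under Rh2(cap)4 catalysis attacks the ring CH2 remote from the bulky carbinol, and collapse of the allylic peroxide gives the conjugated enone; no stereocentre.

Step 3
Reactants: 3 3-(2-hydroxypropan-2-yl)cyclohex-2-en-1-one
Product: 4 (1R,6R)-6-(2-hydroxypropan-2-yl)-7-oxabicyclo[4.1.0]heptan-2-one
Conditions: 9-amino-9-deoxy-epi-quinidine (10 mol%), CF3CO2H (20 mol%), 50% aq. H2O2 (1.5 equiv), dioxane, 40 °C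
Reagents that add atoms: hydrogen peroxide, OO
Why: amine-salt (iminium) catalysed Weitz–Scheffer epoxidation: hydroperoxide adds to the β-carbon of the chiral iminium ion and the peroxy-enamine closes to the oxirane, so both C–O bonds and both stereocentres (1R,6R) are set by the catalyst.

Step 4
Reactants: 3 3-(2-hydroxypropan-2-yl)cyclohex-2-en-1-one
Product: 5 (1S,6S)-6-(2-hydroxypropan-2-yl)-7-oxabicyclo[4.1.0]heptan-2-one
Conditions: 9-amino-9-deoxy-epi-quinine (10 mol%), CF3CO2H (20 mol%), 50% aq. H2O2 (1.5 equiv), dioxane, 40 °C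
Reagents that add atoms: hydrogen peroxide, OO
Why: the same iminium-catalysed Weitz–Scheffer epoxidation with the pseudo-enantiomeric amine delivers oxygen to the opposite face and gives the (1S,6S) antipode.

Step 5
Reactants: 4 (1R,6R)-6-(2-hydroxypropan-2-yl)-7-oxabicyclo[4.1.0]heptan-2-one
Product: 7 (2R,3R)-3-acetyl-2-[(tert-butyldimethylsilyl)oxy]-3-methylcyclohexan-1-one, via epoxy silyl ether 6 (not isolated)
Conditions: TBSOTf (1.3 equiv), 2,6-di-tert-butyl-4-methylpyridine (1.5 equiv), CH2Cl2, −78 → −20 °C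
Reagents that add atoms: tert-butyldimethylsilyl trifluoromethanesulfonate, CC(C)(C)[Si](C)(C)OS(=O)(=O)C(F)(F)F
Why: Proposed new method: silyl-triflate-triggered semipinacol 1,2-methyl shift in an α,β-epoxy ketone that carries a β-dimethylcarbinol; TBSOTf caps the carbinol (6) and then silylates the oxirane oxygen, only the tertiary β C–O bond can ionise (the α-carbon is deactivated by the ketone), and a carbinol methyl antiperiplanar to that bond migrates in concert, pushed by the siloxy oxygen, whose silyl group is then released; the methyl therefore enters anti to the oxygen that stays on C2, and the new acetyl group is cis to the silyloxy group (2R,3R). The closest known reaction type is the Tsuchihashi–Suzuki semipinacol rearrangement of 2,3-epoxy alcohol silyl ethers (Jung non-aldol aldol); what is new is methyl migration inside an epoxy ketone, where acyl shift with ring contraction is the usual course.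

Step 6
Reactants: 5 (1S,6S)-6-(2-hydroxypropan-2-yl)-7-oxabicyclo[4.1.0]heptan-2-one
Product: 9 (2S,3S)-3-acetyl-2-[(tert-butyldimethylsilyl)oxy]-3-methylcyclohexan-1-one, via epoxy silyl ether 8 (not isolated)
Conditions: TBSOTf (1.3 equiv), 2,6-di-tert-butyl-4-methylpyridine (1.5 equiv), CH2Cl2, −78 → −20 °C
Reagents that add atoms: tert-butyldimethylsilyl trifluoromethanesulfonate, CC(C)(C)[Si](C)(C)OS(=O)(=O)C(F)(F)F
Why: Proposed new method: the same silyl-triflate-triggered semipinacol 1,2-methyl shift as in step 5 (anti migration onto the tertiary oxirane carbon, oxygen retained on C2; closest known type the Tsuchihashi–Suzuki semipinacol rearrangement), run on the antipode to give the (2S,3S) ketone.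

Step 7
Reactants: 7 (2R,3R)-3-acetyl-2-[(tert-butyldimethylsilyl)oxy]-3-methylcyclohexan-1-one; 10 butane-1,4-diylbis(triphenylphosphonium) dibromide
Product: 12 [(4Z)-4-{(2S,3R)-3-acetyl-2-[(tert-butyldimethylsilyl)oxy]-3-methylcyclohexylidene}butyl]triphenylphosphonium bromide, via phosphonium ylide 11 (not isolated)
Conditions: 10 (3 equiv), KN(SiMe3)2 (3 equiv), THF, 0 °C; then 7, −78 → 0 °C; SiO2 (CH2Cl2/MeOH)
Reagents that add atoms: none
Why: Wittig olefination of an α-silyloxy ketone with a non-stabilised ylide (Still-type Z-selective variant): under kinetic control the ylide chain ends up cis to the oxygen-bearing α-carbon (Z alkene), the neopentyl acetyl group is too hindered to react, and the second phosphonium is kept for step 8.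

Step 8
Reactants: 12 [(4Z)-4-{(2S,3R)-3-acetyl-2-[(tert-butyldimethylsilyl)oxy]-3-methylcyclohexylidene}butyl]triphenylphosphonium bromide; 9 (2S,3S)-3-acetyl-2-[(tert-butyldimethylsilyl)oxy]-3-methylcyclohexan-1-one
Product: 14 meso-(1Z,4Z)-1,4-bis{3-acetyl-2-[(tert-butyldimethylsilyl)oxy]-3-methylcyclohexylidene}butane (ring A 2S,3R; ring B 2R,3S), via alkenyl ylide 13 (not isolated)
Conditions: KN(SiMe3)2 (1.05 equiv), THF, −78 °C; then 9 (1.2 equiv), −78 → 0 °C
Reagents that add atoms: none
Why: second Still-type Z-selective Wittig reaction; the ylide carries the ring derived from 7 and the ketone 9 is its antipode, so the dimer can only be the meso compound with both alkenes Z.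

Step 9
Reactants: 14 meso-(1Z,4Z)-1,4-bis{3-acetyl-2-[(tert-butyldimethylsilyl)oxy]-3-methylcyclohexylidene}butane; 15 1-bromo-2-methylprop-1-ene
Product: 16 meso-(1Z,4Z)-1,4-bis{2-[(tert-butyldimethylsilyl)oxy]-3-methyl-3-(4-methylpent-3-enoyl)cyclohexylidene}butane (ring A 2S,3R; ring B 2R,3S)
Conditions: LiN(SiMe3)2 (4.4 equiv), Pd2(dba)3 (2.5 mol%), P(t-Bu)3 (10 mol%), 15 (2.4 equiv), THF, 0 °C → rt; AcOH, −78 °C
Reagents that add atoms: none
Why: Pd2(dba)3/P(t-Bu)3-catalysed α-alkenylation of ketone enolates (Buchwald–Hartwig-type enolate coupling): only the two methyl groups can be enolised, and kinetic α-protonation of the product dienolates gives the β,γ-unsaturated ketones; no stereocentre is touched.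

Step 10
Reactants: 16 meso-(1Z,4Z)-1,4-bis{2-[(tert-butyldimethylsilyl)oxy]-3-methyl-3-(4-methylpent-3-enoyl)cyclohexylidene}butane
Product: 17 meso-(1Z,4Z)-1,4-bis[2-hydroxy-3-methyl-3-(4-methylpent-3-enoyl)cyclohexylidene]butane (ring A 2S,3R; ring B 2R,3S; the target)
Conditions: HF·pyridine, pyridine/THF, 0 °C → rt
Reagents that add atoms: none
Why: fluoride-driven Si–O cleavage under mildly acidic, non-basic conditions spares the β-hydroxy ketone (no retro-aldol) and the β,γ-enone (no conjugation).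

## Compound list

1 | 1-(cyclohex-1-en-1-yl)ethan-1-one (1-acetylcyclohexene) | CC(=O)C1=CCCCC1 | starting material
2 | 2-(cyclohex-1-en-1-yl)propan-2-ol | CC(C)(O)C1=CCCCC1 | intermediate
3 | 3-(2-hydroxypropan-2-yl)cyclohex-2-en-1-one | CC(C)(O)C1=CC(=O)CCC1 | intermediate
4 | (1R,6R)-6-(2-hydroxypropan-2-yl)-7-oxabicyclo[4.1.0]heptan-2-one | O=C1CCC[C@@]2(C(C)(C)O)O[C@@H]12 | intermediate
5 | (1S,6S)-6-(2-hydroxypropan-2-yl)-7-oxabicyclo[4.1.0]heptan-2-one | O=C1CCC[C@]2(C(C)(C)O)O[C@H]12 | intermediate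
6 | (1R,6R)-6-{2-[(tert-butyldimethylsilyl)oxy]propan-2-yl}-7-oxabicyclo[4.1.0]heptan-2-one | O=C1CCC[C@@]2(C(C)(C)O[Si](C)(C)C(C)(C)C)O[C@@H]12 | intermediate (not isolated)
7 | (2R,3R)-3-acetyl-2-[(tert-butyldimethylsilyl)oxy]-3-methylcyclohexan-1-one | CC(=O)[C@]1(C)CCCC(=O)[C@@H]1O[Si](C)(C)C(C)(C)C | intermediate
8 | (1S,6S)-6-{2-[(tert-butyldimethylsilyl)oxy]propan-2-yl}-7-oxabicyclo[4.1.0]heptan-2-one | O=C1CCC[C@]2(C(C)(C)O[Si](C)(C)C(C)(C)C)O[C@H]12 | intermediate (not isolated)
9 | (2S,3S)-3-acetyl-2-[(tert-butyldimethylsilyl)oxy]-3-methylcyclohexan-1-one | CC(=O)[C@@]1(C)CCCC(=O)[C@H]1O[Si](C)(C)C(C)(C)C | intermediate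
10 | butane-1,4-diylbis(triphenylphosphonium) dibromide | [Br-].[Br-].c1ccccc1[P+](c1ccccc1)(c1ccccc1)CCCC[P+](c1ccccc1)(c1ccccc1)c1ccccc1 | starting material
11 | triphenyl[4-(triphenyl-λ5-phosphanylidene)butyl]phosphonium bromide | [Br-].c1ccccc1P(c1ccccc1)(c1ccccc1)=CCCC[P+](c1ccccc1)(c1ccccc1)c1ccccc1 | intermediate (not isolated)
12 | [(4Z)-4-{(2S,3R)-3-acetyl-2-[(tert-butyldimethylsilyl)oxy]-3-methylcyclohexylidene}butyl]triphenylphosphonium bromide | CC(=O)[C@]1(C)CCC/C(=C/CCC[P+](c2ccccc2)(c2ccccc2)c2ccccc2)[C@@H]1O[Si](C)(C)C(C)(C)C.[Br-] | intermediate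
13 | 1-[(1R,2S,3Z)-2-[(tert-butyldimethylsilyl)oxy]-1-methyl-3-[4-(triphenyl-λ5-phosphanylidene)butylidene]cyclohexyl]ethan-1-one | CC(=O)[C@]1(C)CCC/C(=C/CCC=P(c2ccccc2)(c2ccccc2)c2ccccc2)[C@@H]1O[Si](C)(C)C(C)(C)C | intermediate (not isolated)
14 | meso-(1Z,4Z)-1,4-bis{3-acetyl-2-[(tert-butyldimethylsilyl)oxy]-3-methylcyclohexylidene}butane (ring A 2S,3R; ring B 2R,3S) | CC(=O)[C@]1(C)CCC/C(=C/CC/C=C2/CCC[C@](C)(C(C)=O)[C@@H]2O[Si](C)(C)C(C)(C)C)[C@@H]1O[Si](C)(C)C(C)(C)C | intermediate
15 | 1-bromo-2-methylprop-1-ene | CC(C)=CBr | starting material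
16 | meso-(1Z,4Z)-1,4-bis{2-[(tert-butyldimethylsilyl)oxy]-3-methyl-3-(4-methylpent-3-enoyl)cyclohexylidene}butane (ring A 2S,3R; ring B 2R,3S) | CC(C)=CCC(=O)[C@]1(C)CCC/C(=C/CC/C=C2/CCC[C@](C)(C(=O)CC=C(C)C)[C@@H]2O[Si](C)(C)C(C)(C)C)[C@@H]1O[Si](C)(C)C(C)(C)C | intermediate
17 | meso-(1Z,4Z)-1,4-bis[2-hydroxy-3-methyl-3-(4-methylpent-3-enoyl)cyclohexylidene]butane (ring A 2S,3R; ring B 2R,3S; in cyclohexanol numbering 1R,2S and 1S,2R) | CC(C)=CCC(=O)[C@]1(C)CCC/C(=C/CC/C=C2/CCC[C@](C)(C(=O)CC=C(C)C)[C@@H]2O)[C@@H]1O | target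

## Step count and risks

Total step count: 10. Longest linear sequence: 8 (steps 1, 2, 3, 5, 7, 8, 9, 10; steps 4 and 6 are the parallel antipodal branch).

Three steps most likely to fail:

Step 5 (the proposed new step; step 6 is its mirror-image twin and shares its fate). The risk is that the ring acyl group or a hydride migrates instead of the carbinol methyl, giving ring contraction or a 1,2-dione. The fallback uses known chemistry and takes the ring ketone out of play before the rearrangement. From 4, NaBH4/CeCl3·7H2O in MeOH (Luche reduction) gives the epoxy diol F1 as a mixture of carbinol epimers, both usable. TESCl/imidazole caps the secondary hydroxyl selectively to give the triethylsilyl ether F2. TBSOTf/2,6-lutidine then effects the classical Tsuchihashi–Suzuki-type semipinacol rearrangement of a ketone-free 2,3-epoxy tertiary alcohol to the rearranged bis(silyl ether) F3. PPTS/MeOH removes the triethylsilyl group to give the alcohol F4, and Dess–Martin periodinane restores the ketone, which returns the route to 7. The mirror-image sequence from 5 passes through the epoxy diol F5, the triethylsilyl ether F6, the bis(silyl ether) F7 and the alcohol F8 and returns to 9.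

Step 3 (and its twin, step 4). The tertiary substituent on the β-carbon may slow peroxide addition to the iminium ion or lower the enantioselectivity. The fallback sets out from 3: uncatalysed Weitz–Scheffer epoxidation (30% H2O2, NaOH, MeOH, 0 °C) gives the racemate of 4 and 5, and the two antipodes are separated by preparative chromatography on a chiral stationary phase. Both antipodes are needed in equal amounts for the meso target, so the resolution wastes nothing, and the route is rejoined at 4 and 5. This fallback makes no new compound (F0).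

Step 7. The twofold salt 10 can give double olefination and phosphonium salts that are hard to separate. The fallback builds the four-carbon linker stepwise. From 7, Wittig reaction with the ylide of but-3-en-1-yl(triphenyl)phosphonium bromide (KN(SiMe3)2, THF, −78 °C) gives the diene ketone F9. Hydroboration of the terminal alkene with 9-BBN and oxidation with NaBO3 gives the primary alcohol F10. I2/PPh3/imidazole (Appel reaction) gives the iodide F11, and PPh3 in MeCN at reflux gives the phosphonium iodide F12. F12 takes the place of 12 in step 8 (same ylide 13, same ketone 9), so the route is rejoined at 14.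

## Further compounds

F1 | step 5 | (1S,6R)-6-(2-hydroxypropan-2-yl)-7-oxabicyclo[4.1.0]heptan-2-ol (both C2 epimers) | OC1CCC[C@@]2(C(C)(C)O)O[C@@H]12
F2 | step 5 | triethylsilyl ether of F1 at the ring hydroxyl (carbinol OH free) | CC[Si](CC)(CC)OC1CCC[C@@]2(C(C)(C)O)O[C@@H]12
F3 | step 5 | 1-[(1R,2R)-2-[(tert-butyldimethylsilyl)oxy]-1-methyl-3-[(triethylsilyl)oxy]cyclohexyl]ethan-1-one (both C3 epimers) | CC(=O)[C@]1(C)CCCC(O[Si](CC)(CC)CC)[C@@H]1O[Si](C)(C)C(C)(C)C
F4 | step 5 | 1-[(1R,2R)-2-[(tert-butyldimethylsilyl)oxy]-3-hydroxy-1-methylcyclohexyl]ethan-1-one (both C3 epimers) | CC(=O)[C@]1(C)CCCC(O)[C@@H]1O[Si](C)(C)C(C)(C)C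
F5 | step 5 | (1R,6S)-6-(2-hydroxypropan-2-yl)-7-oxabicyclo[4.1.0]heptan-2-ol (both C2 epimers) | OC1CCC[C@]2(C(C)(C)O)O[C@H]12
F6 | step 5 | triethylsilyl ether of F5 at the ring hydroxyl (carbinol OH free) | CC[Si](CC)(CC)OC1CCC[C@]2(C(C)(C)O)O[C@H]12
F7 | step 5 | 1-[(1S,2S)-2-[(tert-butyldimethylsilyl)oxy]-1-methyl-3-[(triethylsilyl)oxy]cyclohexyl]ethan-1-one (both C3 epimers) | CC(=O)[C@@]1(C)CCCC(O[Si](CC)(CC)CC)[C@H]1O[Si](C)(C)C(C)(C)C
F8 | step 5 | 1-[(1S,2S)-2-[(tert-butyldimethylsilyl)oxy]-3-hydroxy-1-methylcyclohexyl]ethan-1-one (both C3 epimers) | CC(=O)[C@@]1(C)CCCC(O)[C@H]1O[Si](C)(C)C(C)(C)C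
F0 | step 3 | none | none
F9 | step 7 | 1-[(1R,2S,3Z)-3-(but-3-en-1-ylidene)-2-[(tert-butyldimethylsilyl)oxy]-1-methylcyclohexyl]ethan-1-one | CC(=O)[C@]1(C)CCC/C(=C/CC=C)[C@@H]1O[Si](C)(C)C(C)(C)C
F10 | step 7 | 1-[(1R,2S,3Z)-2-[(tert-butyldimethylsilyl)oxy]-3-(4-hydroxybutylidene)-1-methylcyclohexyl]ethan-1-one | CC(=O)[C@]1(C)CCC/C(=C/CCCO)[C@@H]1O[Si](C)(C)C(C)(C)C
F11 | step 7 | 1-[(1R,2S,3Z)-2-[(tert-butyldimethylsilyl)oxy]-3-(4-iodobutylidene)-1-methylcyclohexyl]ethan-1-one | CC(=O)[C@]1(C)CCC/C(=C/CCCI)[C@@H]1O[Si](C)(C)C(C)(C)C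
F12 | step 7 | [(4Z)-4-{(2S,3R)-3-acetyl-2-[(tert-butyldimethylsilyl)oxy]-3-methylcyclohexylidene}butyl]triphenylphosphonium iodide | CC(=O)[C@]1(C)CCC/C(=C/CCC[P+](c2ccccc2)(c2ccccc2)c2ccccc2)[C@@H]1O[Si](C)(C)C(C)(C)C.[I-]
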